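## Analysis of the target

Target 20 is a dearomatised acylphloroglucinol. Chromanone locants are used throughout: ring B is the dihydropyran-4-one O1–C2–C3–C4–C4a–C8a, ring A the carbocycle C4a–C5–C6–C7–C8–C8a. Ring A is a cross-conjugated dienone: the C5 enol hydroxyl is chelated to C4=O, C6 carries the benzylic carbon of a 3-phenylpropanoic acid arm, C7 is a ketone, and C8 is an all-carbon quaternary centre bearing a prenyl and a lavandulyl group. There are five stereocentres in four separate units: C2/C3 (2R,3R, trans-dimethyl, the only contiguous pair), C8 (S), the benzylic carbon (S) and the lavandulyl methine (R). These units are separated by sp2 carbons or CH2 groups, so none can relay its configuration to another. The sensitive points are the epimerisable C3, ring B (a retro-oxa-Michael opening would erase C2), the acidic β-triketone enol, three alkenes that rule out hydrogenation and strong acid once present, and a carboxylic acid that can close onto O5. The synthesis is hard for three reasons: C6 and C8 must be told apart on a ring that derives from threefold-symmetric phloroglucinol; C8 must be made quaternary with control although lavandulyl is a β-branched homoallylic alkyl group and a poor electrophile; and the benzylic centre is remote from everything else. The strategy rests on the O1–C2 bond, which lies β to the C4 carbonyl: ring B is the conjugate adduct of the ring A oxygen on C8a to a tigloyl ketone on C4a. On a 2,4,6-trihydroxyphenyl ketone both ortho oxygens are equivalent, so ring B can be closed first and enantioselectively, and the product then distinguishes 5-OH from 7-OH for all later steps.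

## Retrosynthetic reasoning

**20 ⇒ 19.** The acid is traced back to the six-membered enol lactone 19, in which the carboxyl group acylates O5 (ring C). The lactone masks the acid and ties up O5 during the carbon–carbon bond formations at C8. Forward, a mild saponification has to open an activated enol ester without touching ring B.

**19 ⇒ 18.** The C8–prenyl bond is cut, giving the aromatic phenol 18 with lavandulyl already on C8. Prenyl goes on last because it is an allylic electrophile that can quaternise a phenoxide carbon through a π-allyl metal complex; lavandulyl cannot do this. Forward, the step must dearomatise ring A at C8 and choose one face of the flat ring, and only a chiral catalyst can do that because the resident centres are remote.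

**18 ⇒ 13 + 17.** The C8–CH2 bond is cut between an sp2 and an sp3 carbon and assigned to a cross-coupling of aryl iodide 13 with organozinc 17. A β-branched homoallylic halide is a poor SN2 partner for a phenoxide carbon, but its zinc derivative transfers cleanly to palladium, and the stereocentre β to zinc is not at risk. Reagent 17 comes from iodide 16, from alcohol 15, obtained by enzymatic resolution of racemic 14. Because the CIP priorities change, the R methine of 20 corresponds to (S)-lavandulol.

**13 ⇒ 12 ⇒ 11.** The iodine is placed at C8 when it is the only ring position left with hydrogen, so no selectivity is needed. The free 7-OH of 12 comes from benzyl ether 11 by hydrogenolysis, which is possible only before any alkene is present.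

**11 ⇒ 10.** The benzylic C–phenyl bond is cut, leading back to the ring-fused coumarin 10 and a phenyl donor. A catalyst-controlled conjugate arylation of a coumarin sets the isolated benzylic centre reliably. A one-step cinnamoyl conjugate addition–lactonisation on the aromatic chromanone would offer no control of C6 versus C8 and none of the benzylic configuration, so the same unit is assembled in three defined operations.

**10 ⇒ 8 ⇒ 7.** The lactone carbons are removed: the C=C of 10 by an intramolecular olefination of an O5-bound ylide with an aldehyde on C6, and the aldehyde carbon of 8 by formylation of 7. In 7 only 5-OH is free, and its only free ortho carbon is C6, so a phenoxide-directed formylation fixes the regiochemistry that electronic effects alone would not.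

**7 ⇒ 6.** The benzyl group is removed. In 6 the 7-OH is acidic and unhindered while 5-OH is locked in a hydrogen bond to C4=O, so selective etherification is straightforward.

**6 ⇒ 4 (key disconnection).** The O1–C2 bond is cut, opening ring B to the tigloyl ketone 4. This removes one ring, one skeletal bond and both ring B stereocentres in one step and leads to a symmetric, two-step precursor. Forward, the closure needs only enone-face selectivity; C3 settles by equilibration to trans.

**4 ⇒ 3 + 2; 2 ⇒ 1.** The aryl–acyl bond is cut to phloroglucinol 3 and acid chloride 2, made from tiglic acid 1. All ring carbons of 3 are equivalent, so the acylation has no regiochemistry; it only has to stop before the enone cyclises.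

## Alternatives that were turned down

**Alternative 1:** The last carbon–carbon bond made would be C6–benzylic carbon, with the whole cinnamoyl unit joined to a ring A that is already dearomatised and carries both C8 chains. Forward, C6 (flanked by the C5 enol and the C7 ketone) adds as a vinylogous acid to the β-carbon of a cinnamoyl acyl ammonium ion generated with a chiral isothiourea, and O5 then closes the enol lactone A1, which is the same compound as 19.
- For it: it is biomimetic and convergent, and it does in one step what steps 5–7 do in three. The nucleophile is a cyclic 1,3-dicarbonyl C–H acid, the best-established partner for this catalysis, and closure on O5 or O7 would both hydrolyse to 20. On step economy for the arm it is the stronger plan.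
- Against it: its substrate needs C8 fully alkylated while C6 is still free. On the aromatic ring nothing then separates C6 from C8 for the lavandulyl and prenyl transfers, and a dearomative prenylation could quaternise C6 as easily. The catalyst would also have to set the benzylic centre beside an acidic triketone that can protonate it, in a matched or mismatched relation with four resident centres.
- Comparison: the chosen route spends two more steps but addresses C6 through the chelated 5-OH while ring A is aromatic. Ring C then blocks C6 and masks O5, leaving C8 as the only carbon open to both alkylations.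

**Alternative 2:** Ring A itself would be assembled from a four-carbon and a two-carbon piece. Forward, the cyclobutenone A2 (both side chains on its sp3 carbon, the ring B carbons as an open-chain enol ether) is heated with an ethyl ynol ether. A 4π opening gives a vinylketene, [2+2] addition forms C6–C7, a second 4π opening follows, and a 6π electrocyclisation re-forms C7–C8; together with the new C5–C4a bond this completes the dienone A3.
- For it: there is no aromatic regiochemistry at all, the quaternary carbon is built by simple enolate alkylations on a small ring, and C2/C3 come from an acyclic chiral building block. On regiochemistry it is stronger than the chosen route.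
- Against it: the carbon that becomes C8 is planar in both ketene intermediates, so its configuration is erased and re-created in the electrocyclisation with nothing to choose the helical sense; both C8 epimers must be expected. The vinylketene also carries a prenyl alkene on its terminus that can trap the ketene intramolecularly. A3 still needs oxidation of the silyl-protected CH2O carbon, ring B closure by C-acylation at C4a, ether cleavage and the entire C6 arm.
- Comparison: the chosen route keeps C8 addressable by a chiral catalyst, with separation after a single step as a reserve, and has a far shorter endgame.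

**Alternative 3:** The C5–C6 bond of ring A would be cut. The precursor A4 is a (2R,3R)-dihydropyranone with a methyl ester on C4a and, on C8a, an acyclic quaternary carbon bearing lavandulyl, prenyl and acetyl. Forward, a lithium amide enolises the acetyl methyl group and a Dieckmann closure onto the ester gives the C6-unsubstituted core A5.
- For it: ring B and C8 are fixed before ring A exists, there is no aromatic regiochemistry, and Dieckmann closure to a six-membered triketone is dependable. In regiochemical certainty it is at least as strong as the chosen route.
- Against it: the difficulty moves into A4. An acyclic all-carbon stereocentre carrying a β-branched lavandulyl group on the β-carbon of a vinylogous ester needs an enantioselective alkylation with an unreactive electrophile or a long detour. The strong base can also remove C3–H and open ring B by β-elimination. A5 still lacks the C6 arm, so the annulation of alternative 1 would have to follow.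
- Comparison: the chosen route reaches its key step in two steps and puts lavandulyl on an sp2 carbon by cross-coupling, so the quaternary centre is closed with the reactive prenyl partner.

Key step: step 3

Remark: immobilised Candida antarctica lipase B is taken to acylate (R)-lavandulol faster than its enantiomer, so the alcohol recovered unreacted is (S)-lavandulol 15.
Remark: the catalyst enantiomers in steps 3 and 7 are those expected from the usual models of each catalyst class; each has a commercial antipode that would replace it without other change if the sense of induction proved opposite. In step 13 both ligand enantiomers are commercial, and whichever gives the drawn configuration is meant.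

## Route

Step 1
Reactants: 1 tiglic acid
Product: 2 tigloyl chloride, (E)-2-methylbut-2-enoyl chloride
Conditions: (COCl)2, DMF (cat.), CH2Cl2, 0 °C to rt
Reagents that add atoms: oxalyl chloride, O=C(Cl)C(Cl)=O
Why: Acid chloride formation through the chloroiminium species from DMF; without base or heat the E double bond is neither isomerised nor moved out of conjugation.

Step 2
Reactants: 3 phloroglucinol; 2 tigloyl chloride
Product: 4 (E)-2-methyl-1-(2,4,6-trihydroxyphenyl)but-2-en-1-one
Conditions: AlCl3 (3.5 equiv), PhNO2–CH2Cl2, 0 °C to rt; ice-cold 1 M HCl quench
Reagents that add atoms: none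
Why: Friedel–Crafts C-acylation of an arene whose three ring CH carbons are equivalent, so only mono-acylation has to be controlled; at or below room temperature the α,β-dimethyl enone should stay open, since its closure to the chromanone normally needs base or heat.

Step 3
Reactants: 4 (E)-2-methyl-1-(2,4,6-trihydroxyphenyl)but-2-en-1-one
Product: 6 (2R,3R)-5,7-dihydroxy-2,3-dimethylchroman-4-one, via chromanone C4 enol 5 (not isolated)
Conditions: quinine (20 mol %), PhCl–THF (10:1), rt, stirred on until the trans:cis ratio is constant
Reagents that add atoms: none
Why: The quinuclidine nitrogen of quinine takes the proton of one of the two equivalent ortho hydroxyls of 4 while the C9 hydroxyl of the alkaloid hydrogen-bonds the ketone, so that phenoxide and enone sit in one chiral ion pair. The phenoxide oxygen then adds to the β-carbon of the tigloyl unit in a 6-endo-trig oxa-Michael closure that forms O1–C2, closes ring B and gives enol 5. The closest known reaction type is the cinchona alkaloid-catalysed intramolecular oxa-Michael addition of ortho-tigloylphenols to 2,3-dimethylchroman-4-ones. C2 is controlled by the catalyst: quinine is the pseudo-enantiomer expected to open the enone face that leads to 2R, and the fixed E geometry of the double bond turns that face choice into one configuration. C3 is under thermodynamic control: protonation of 5 and re-enolisation by the amine converge on the trans, diequatorial 3R isomer without breaking the O1–C2 bond. The only selectivity the step needs is between the two enone faces, because both ortho hydroxyls lead to the same chromanone and the para hydroxyl cannot reach the β-carbon; the intramolecular hydrogen bond of the ortho-hydroxy ketone holds the reacting conformer. The uncatalysed closure is kept slow by an aprotic, weakly polar medium and by freeing 4 of acid and aluminium salts before use.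

Step 4
Reactants: 6 (2R,3R)-5,7-dihydroxy-2,3-dimethylchroman-4-one
Product: 7 (2R,3R)-7-benzyloxy-5-hydroxy-2,3-dimethylchroman-4-one
Conditions: BnOH, PPh3, DIAD, THF, 0 °C to rt
Reagents that add atoms: benzyl alcohol, OCc1ccccc1
Why: Mitsunobu etherification takes the more acidic, unhindered 7-OH (para to the carbonyl) and leaves 5-OH, which is held in the hydrogen bond to C4=O; the near-neutral conditions avoid carbonate bases that could open ring B.

Step 5
Reactants: 7 (2R,3R)-7-benzyloxy-5-hydroxy-2,3-dimethylchroman-4-one
Product: 8 (2R,3R)-7-benzyloxy-5-hydroxy-2,3-dimethyl-4-oxochromane-6-carbaldehyde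
Conditions: MgCl2, Et3N, (CH2O)n, MeCN, reflux; then 1 M HCl
Reagents that add atoms: formaldehyde (as paraformaldehyde), C=O
Why: Casnati–Skattebøl ortho-formylation: the magnesium phenoxide of 5-OH delivers formaldehyde to its only free ortho carbon, C6, and a second formaldehyde oxidises the resulting benzylic alkoxide to the aldehyde. C8 is para to this oxygen and lies outside the chelate-controlled transfer.

Step 6
Reactants: 8 (2R,3R)-7-benzyloxy-5-hydroxy-2,3-dimethyl-4-oxochromane-6-carbaldehyde
Product: 10 (8R,9R)-5-(benzyloxy)-8,9-dimethyl-8,9-dihydro-2H,10H-pyrano[2,3-f]chromene-2,10-dione, via O5 phosphoranylideneacetate ester 9 (not isolated)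
Conditions: Ph3P=C=C=O, toluene, 90 °C
Reagents that add atoms: (triphenylphosphoranylidene)ketene, O=C=C=P(c1ccccc1)(c1ccccc1)c1ccccc1
Why: The phenolic O–H adds across the ketene ylide to give ester ylide 9, and an intramolecular Wittig olefination with the neighbouring aldehyde closes the 2-pyranone with the cis double bond the ring requires. The lactone oxygen is thereby fixed as O5 and the β-carbon sits on C6.

Step 7
Reactants: 10 (8R,9R)-5-(benzyloxy)-8,9-dimethyl-8,9-dihydro-2H,10H-pyrano[2,3-f]chromene-2,10-dione
Product: 11 (4S,8R,9R)-5-(benzyloxy)-8,9-dimethyl-4-phenyl-3,4,8,9-tetrahydro-2H,10H-pyrano[2,3-f]chromene-2,10-dione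
Conditions: PhB(OH)2 (5 equiv), Rh(acac)(C2H4)2 (3 mol %), (S)-SEGPHOS (3.3 mol %), dioxane–H2O (10:1), 60 °C
Reagents that add atoms: phenylboronic acid, OB(O)c1ccccc1
Why: Hayashi–Miyaura conjugate addition of a phenylrhodium species to the coumarin double bond, followed by hydrolysis of the rhodium enolate. The benzylic centre is set by the ligand (the R ligand gives R-4-arylchroman-2-ones from simple coumarins, so the S ligand is taken for the S centre); the C2/C3 centres are too far away to interfere.

Step 8
Reactants: 11 (4S,8R,9R)-5-(benzyloxy)-8,9-dimethyl-4-phenyl-3,4,8,9-tetrahydro-2H,10H-pyrano[2,3-f]chromene-2,10-dione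
Product: 12 (4S,8R,9R)-5-hydroxy-8,9-dimethyl-4-phenyl-3,4,8,9-tetrahydro-2H,10H-pyrano[2,3-f]chromene-2,10-dione
Conditions: H2 (1 atm), Pd/C, EtOAc, rt
Reagents that add atoms: none
Why: Hydrogenolysis of the benzyl ether at the last point where the molecule has no alkene and no aryl iodide; the aprotic solvent keeps the aryl ester lactone closed, and the electron-rich aryl ketone should not be reduced at this pressure.

Step 9
Reactants: 12 (4S,8R,9R)-5-hydroxy-8,9-dimethyl-4-phenyl-3,4,8,9-tetrahydro-2H,10H-pyrano[2,3-f]chromene-2,10-dione
Product: 13 (4S,8R,9R)-5-hydroxy-6-iodo-8,9-dimethyl-4-phenyl-3,4,8,9-tetrahydro-2H,10H-pyrano[2,3-f]chromene-2,10-dione (iodine on chromanone C8)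
Conditions: NIS, CH2Cl2, 0 °C
Reagents that add atoms: N-iodosuccinimide, O=C1CCC(=O)N1I
Why: Electrophilic aromatic iodination ortho to the free 7-OH; chromanone C8 is the only ring carbon still bearing hydrogen, so no regiochemical choice is left.

Step 10
Reactants: 14 racemic lavandulol
Product: 15 (S)-lavandulol, (2S)-5-methyl-2-(prop-1-en-2-yl)hex-4-en-1-ol
Conditions: immobilised Candida antarctica lipase B, vinyl acetate, hexane, rt, run past half conversion; chromatography
Reagents that add atoms: none
Why: Lipase-mediated kinetic resolution by irreversible transesterification; taking the conversion beyond one half raises the enantiomeric purity of the unreacted alcohol even if the enzyme's selectivity for this β-branched primary alcohol should be moderate.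

Step 11
Reactants: 15 (S)-lavandulol
Product: 16 (S)-lavandulyl iodide, (3S)-3-(iodomethyl)-2,6-dimethylhepta-1,5-diene
Conditions: I2, PPh3, imidazole, CH2Cl2, 0 °C to rt
Reagents that add atoms: iodine, II
Why: Appel-type iodination of a primary alcohol; substitution occurs at the CH2 group, so the adjacent stereocentre is untouched.

Step 12
Reactants: 16 (S)-lavandulyl iodide; 13 (4S,8R,9R)-5-hydroxy-6-iodo-8,9-dimethyl-4-phenyl-3,4,8,9-tetrahydro-2H,10H-pyrano[2,3-f]chromene-2,10-dione
Product: 18 (4S,8R,9R)-5-hydroxy-8,9-dimethyl-6-[(2R)-5-methyl-2-(prop-1-en-2-yl)hex-4-en-1-yl]-4-phenyl-3,4,8,9-tetrahydro-2H,10H-pyrano[2,3-f]chromene-2,10-dione, via (S)-lavandulylzinc iodide 17 (not isolated)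
Conditions: 16, Zn dust (activated with BrCH2CH2Br and Me3SiCl), LiCl, THF, 40 °C; then 13, Pd(OAc)2 (5 mol %), SPhos (10 mol %), THF, rt to 40 °C, 17 in excess (3 equiv)
Reagents that add atoms: none
Why: Negishi sp2–sp3 cross-coupling; palladium with SPhos couples primary alkylzinc halides with hindered aryl iodides faster than the zinc reagent is protonated by a free phenol. The lactone and ketone are inert to organozinc halides, and the stereocentre β to zinc cannot epimerise.

Step 13
Reactants: 18 (4S,8R,9R)-5-hydroxy-8,9-dimethyl-6-[(2R)-5-methyl-2-(prop-1-en-2-yl)hex-4-en-1-yl]-4-phenyl-3,4,8,9-tetrahydro-2H,10H-pyrano[2,3-f]chromene-2,10-dione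
Product: 19 enol lactone of the target: ring A dearomatised with prenyl and lavandulyl on C8 (S), C7 ketone, and the C5 enol oxygen acylated by the carboxyl carbon of the C6 arm (2R,3R; benzylic S; lavandulyl R)
Conditions: tert-butyl prenyl carbonate (1.3 equiv), Pd2(dba)3·CHCl3 (2.5 mol %), enantiopure DACH-phenyl Trost ligand (7.5 mol %) of the sense that gives 19, THF, 0 °C to rt
Reagents that add atoms: tert-butyl (3-methylbut-2-en-1-yl) carbonate, CC(C)=CCOC(=O)OC(C)(C)C
Why: Proposed new method: zerovalent palladium ionises the carbonate to a cationic π-prenyl complex and tert-butoxide, which deprotonates the acidic 7-OH of 18; the phenoxide attacks the unsubstituted allyl terminus through C8, the ortho carbon whose alkylation keeps the O1–C8a=C4a–C4=O vinylogous ester, while O-prenylation is reversible under the catalyst and C6 is shielded by ring C. The chiral pocket of the ligand has to choose the face of the flat phenoxide and so set C8 (S), since the resident centres are too remote to bias it; the closest known reaction types are the palladium-catalysed asymmetric allylic dearomatisation of substituted naphthols and the non-selective dearomative prenylation of acylphloroglucinols.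

Step 14
Reactants: 19 enol lactone of the target
Product: 20 (3S)-3-{(2R,3R,8S)-5-hydroxy-2,3-dimethyl-8-(3-methylbut-2-en-1-yl)-8-[(2R)-5-methyl-2-(prop-1-en-2-yl)hex-4-en-1-yl]-4,7-dioxo-3,4,7,8-tetrahydro-2H-chromen-6-yl}-3-phenylpropanoic acid (target, CNP0150579.1)
Conditions: LiOH (3 equiv), THF–H2O, 0 °C; then 1 M HCl to pH 3, 0 °C
Reagents that add atoms: lithium hydroxide, [Li+].[OH-]
Why: Saponification of the enol lactone, an activated ester, releases the carboxylate and the β-triketone enolate. The anionic ring A resists both C3 deprotonation and retro-oxa-Michael opening of ring B, and cold acidification should give the free acid without relactonisation.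

## Compound list

1 | tiglic acid, (E)-2-methylbut-2-enoic acid | C/C=C(\C)C(=O)O | starting material
2 | tigloyl chloride, (E)-2-methylbut-2-enoyl chloride | C/C=C(\C)C(Cl)=O | intermediate
3 | phloroglucinol | Oc1cc(O)cc(O)c1 | starting material
4 | (E)-2-methyl-1-(2,4,6-trihydroxyphenyl)but-2-en-1-one | C/C=C(\C)C(=O)c1c(O)cc(O)cc1O | intermediate
5 | (2R)-2,3-dimethyl-2H-chromene-4,5,7-triol (C4 enol of the chromanone) | C[C@H]1Oc2cc(O)cc(O)c2C(O)=C1C | intermediate
6 | (2R,3R)-5,7-dihydroxy-2,3-dimethylchroman-4-one | C[C@H]1Oc2cc(O)cc(O)c2C(=O)[C@@H]1C | intermediate
7 | (2R,3R)-7-benzyloxy-5-hydroxy-2,3-dimethylchroman-4-one | C[C@H]1Oc2cc(OCc3ccccc3)cc(O)c2C(=O)[C@@H]1C | intermediate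
8 | (2R,3R)-7-benzyloxy-5-hydroxy-2,3-dimethyl-4-oxochromane-6-carbaldehyde | C[C@H]1Oc2cc(OCc3ccccc3)c(C=O)c(O)c2C(=O)[C@@H]1C | intermediate
9 | (2R,3R)-7-benzyloxy-6-formyl-2,3-dimethyl-4-oxochroman-5-yl (triphenylphosphoranylidene)acetate | C[C@H]1Oc2cc(OCc3ccccc3)c(C=O)c(OC(=O)C=P(c3ccccc3)(c3ccccc3)c3ccccc3)c2C(=O)[C@@H]1C | intermediate
10 | (8R,9R)-5-(benzyloxy)-8,9-dimethyl-8,9-dihydro-2H,10H-pyrano[2,3-f]chromene-2,10-dione (coumarin lactone on O5/C6 of the chromanone) | C[C@H]1Oc2cc(OCc3ccccc3)c4C=CC(=O)Oc4c2C(=O)[C@@H]1C | intermediate
11 | (4S,8R,9R)-5-(benzyloxy)-8,9-dimethyl-4-phenyl-3,4,8,9-tetrahydro-2H,10H-pyrano[2,3-f]chromene-2,10-dione | C[C@H]1Oc2cc(OCc3ccccc3)c4[C@H](c5ccccc5)CC(=O)Oc4c2C(=O)[C@@H]1C | intermediate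
12 | (4S,8R,9R)-5-hydroxy-8,9-dimethyl-4-phenyl-3,4,8,9-tetrahydro-2H,10H-pyrano[2,3-f]chromene-2,10-dione | C[C@H]1Oc2cc(O)c4[C@H](c5ccccc5)CC(=O)Oc4c2C(=O)[C@@H]1C | intermediate
13 | (4S,8R,9R)-5-hydroxy-6-iodo-8,9-dimethyl-4-phenyl-3,4,8,9-tetrahydro-2H,10H-pyrano[2,3-f]chromene-2,10-dione | C[C@H]1Oc2c(I)c(O)c4[C@H](c5ccccc5)CC(=O)Oc4c2C(=O)[C@@H]1C | intermediate
14 | racemic lavandulol, 5-methyl-2-(prop-1-en-2-yl)hex-4-en-1-ol | CC(C)=CCC(CO)C(C)=C | starting material
15 | (S)-lavandulol | C=C(C)[C@H](CC=C(C)C)CO | intermediate
16 | (S)-lavandulyl iodide, (3S)-3-(iodomethyl)-2,6-dimethylhepta-1,5-diene | C=C(C)[C@H](CC=C(C)C)CI | intermediate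
17 | (S)-lavandulylzinc iodide | C=C(C)[C@H](CC=C(C)C)C[Zn]I | intermediate
18 | (4S,8R,9R)-5-hydroxy-8,9-dimethyl-6-[(2R)-5-methyl-2-(prop-1-en-2-yl)hex-4-en-1-yl]-4-phenyl-3,4,8,9-tetrahydro-2H,10H-pyrano[2,3-f]chromene-2,10-dione (lavandulyl on chromanone C8) | C=C(C)[C@H](CC=C(C)C)Cc1c(O)c2c(OC(=O)C[C@H]2c3ccccc3)c4c1O[C@H](C)[C@@H](C)C4=O | intermediate
19 | enol lactone of the target (O5 acylated by the C6 arm; 2R,3R,8S; benzylic S; lavandulyl R) | C=C(C)[C@H](CC=C(C)C)C[C@]1(CC=C(C)C)C(=O)C3=C(OC(=O)C[C@H]3c4ccccc4)C2=C1O[C@H](C)[C@@H](C)C2=O | intermediate
20 | (3S)-3-{(2R,3R,8S)-5-hydroxy-2,3-dimethyl-8-(3-methylbut-2-en-1-yl)-8-[(2R)-5-methyl-2-(prop-1-en-2-yl)hex-4-en-1-yl]-4,7-dioxo-3,4,7,8-tetrahydro-2H-chromen-6-yl}-3-phenylpropanoic acid | C=C(C)[C@H](CC=C(C)C)C[C@]1(CC=C(C)C)C(=O)C([C@@H](CC(=O)O)c2ccccc2)=C(O)C2=C1O[C@H](C)[C@@H](C)C2=O | target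

## Step count and least certain steps

Total: 14 steps. Longest linear sequence: 12 steps (steps 1–9 and 12–14); steps 10 and 11 prepare the side chain.

**Step 13 (Proposed new method).** Most likely failure: poor facial selectivity at C8, because both ortho neighbours of the reacting carbon are oxygen-bearing and the ligand pocket may not distinguish the faces. Re-ionisation of the C8–prenyl bond, which would expel a stabilised phenoxide, could also erode the ratio, and O-prenylation or attack at the substituted allyl terminus may compete. Fallback with known chemistry, from 18 back to 19: non-selective Tsuji–Trost dearomative prenylation with Pd(PPh3)4 and the same carbonate in THF, as established for acylphloroglucinol phenoxides. This should give 19 together with the 8R epimer of the enol lactone F1; the two diastereomers are separated by preparative HPLC and the route continues from 19.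

**Step 3 (key step).** Most likely failure: loss of enantiopurity through uncatalysed closure of the free triol, or unproductive salt formation between the alkaloid and the acidic para hydroxyl, which would slow the catalysed path; C3 may also equilibrate incompletely. Fallback, from 3 back to 6, sets C2 from a chiral building block. Mitsunobu etherification of excess 3 with methyl (2S,3S)-3-hydroxy-2-methylbutanoate (PPh3, DIAD, THF; inversion at the carbinol carbon) gives methyl (2S,3R)-3-(3,5-dihydroxyphenoxy)-2-methylbutanoate F2. Saponification (LiOH, THF–H2O) gives (2S,3R)-3-(3,5-dihydroxyphenoxy)-2-methylbutanoic acid F3. Intramolecular Friedel–Crafts acylation (P2O5 in MeSO3H, rt) gives the cis chromanone (2R,3S)-5,7-dihydroxy-2,3-dimethylchroman-4-one F4, and Et3N in CH2Cl2 epimerises C3 to give 6.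

**Step 2.** Most likely failure: premature Lewis-acid-promoted closure of the enone to the racemic chromanone, or HCl addition across the enone, either of which removes the substrate of the key step. Fallback, from 3 and 2 back to 4. 3 is converted into 1,3,5-tris(methoxymethoxy)benzene F5 (MeOCH2Cl, i-Pr2NEt, CH2Cl2). Lithiation between two acetal groups (n-BuLi, THF, 0 °C) gives [2,4,6-tris(methoxymethoxy)phenyl]lithium F6. This is acylated with (E)-N-methoxy-N,2-dimethylbut-2-enamide F7, made from 2 and MeNH(OMe)·HCl with pyridine, to give (E)-2-methyl-1-[2,4,6-tris(methoxymethoxy)phenyl]but-2-en-1-one F8. HCl in MeOH at rt removes the three acetals and returns 4.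

**Step 7.** Most likely failure: slow insertion because the benzyloxy group sits peri to the accepting carbon, so that protodeboronation of the boronic acid outruns the addition; hydrolytic opening of the lactone is a lesser risk. Fallback, from 7 directly to 11, bypassing 8 and 10: oxidative N-heterocyclic carbene catalysis with cinnamaldehyde (chiral aminoindanol-derived triazolium salt, base, 3,3',5,5'-tetra-tert-butyldiphenoquinone, toluene). The cinnamoyl acyl azolium is attacked by C6, and O5, the only free hydroxyl, closes the lactone. This path makes no compound outside the list.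

**Step 12.** Most likely failure: protonolysis of the zinc reagent by the phenol and slow oxidative addition to the electron-rich zinc phenoxide, or β-hydride elimination from the alkylpalladium intermediate, giving reduced arene. Fallback, from 13 back to 18. Silylation (t-BuMe2SiCl, imidazole, CH2Cl2) gives (4S,8R,9R)-5-[(tert-butyldimethylsilyl)oxy]-6-iodo-8,9-dimethyl-4-phenyl-3,4,8,9-tetrahydro-2H,10H-pyrano[2,3-f]chromene-2,10-dione F9. Nickel-catalysed reductive cross-electrophile coupling with 16 (NiBr2(dme), 4,4'-di-tert-butyl-2,2'-bipyridine, Zn, DMA) gives the silyl ether of 18, (4S,8R,9R)-5-[(tert-butyldimethylsilyl)oxy]-8,9-dimethyl-6-[(2R)-5-methyl-2-(prop-1-en-2-yl)hex-4-en-1-yl]-4-phenyl-3,4,8,9-tetrahydro-2H,10H-pyrano[2,3-f]chromene-2,10-dione F10. Buffered fluoride (Bu4NF, AcOH, THF) then returns 18.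

## Further compounds

F1 | step 13 | 8R epimer of enol lactone 19 | C=C(C)[C@H](CC=C(C)C)C[C@@]1(CC=C(C)C)C(=O)C3=C(OC(=O)C[C@H]3c4ccccc4)C2=C1O[C@H](C)[C@@H](C)C2=O
F2 | step 3 | methyl (2S,3R)-3-(3,5-dihydroxyphenoxy)-2-methylbutanoate | C[C@@H](Oc1cc(O)cc(O)c1)[C@H](C)C(=O)OC
F3 | step 3 | (2S,3R)-3-(3,5-dihydroxyphenoxy)-2-methylbutanoic acid | C[C@@H](Oc1cc(O)cc(O)c1)[C@H](C)C(=O)O
F4 | step 3 | (2R,3S)-5,7-dihydroxy-2,3-dimethylchroman-4-one | C[C@H]1Oc2cc(O)cc(O)c2C(=O)[C@H]1C
F5 | step 2 | 1,3,5-tris(methoxymethoxy)benzene | COCOc1cc(OCOC)cc(OCOC)c1
F6 | step 2 | [2,4,6-tris(methoxymethoxy)phenyl]lithium | [Li]c1c(OCOC)cc(OCOC)cc1OCOC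
F7 | step 2 | (E)-N-methoxy-N,2-dimethylbut-2-enamide | C/C=C(\C)C(=O)N(C)OC
F8 | step 2 | (E)-2-methyl-1-[2,4,6-tris(methoxymethoxy)phenyl]but-2-en-1-one | C/C=C(\C)C(=O)c1c(OCOC)cc(OCOC)cc1OCOC
F0 | step 7 | none | none
F9 | step 12 | (4S,8R,9R)-5-[(tert-butyldimethylsilyl)oxy]-6-iodo-8,9-dimethyl-4-phenyl-3,4,8,9-tetrahydro-2H,10H-pyrano[2,3-f]chromene-2,10-dione | C[C@H]1Oc2c(I)c(O[Si](C)(C)C(C)(C)C)c4[C@H](c5ccccc5)CC(=O)Oc4c2C(=O)[C@@H]1C
F10 | step 12 | (4S,8R,9R)-5-[(tert-butyldimethylsilyl)oxy]-8,9-dimethyl-6-[(2R)-5-methyl-2-(prop-1-en-2-yl)hex-4-en-1-yl]-4-phenyl-3,4,8,9-tetrahydro-2H,10H-pyrano[2,3-f]chromene-2,10-dione | C=C(C)[C@H](CC=C(C)C)Cc1c(O[Si](C)(C)C(C)(C)C)c2c(OC(=O)C[C@H]2c3ccccc3)c4c1O[C@H](C)[C@@H](C)C4=O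
A1 | alternative 1 | enol lactone of the target on O5 (identical with 19) | C=C(C)[C@H](CC=C(C)C)C[C@]1(CC=C(C)C)C(=O)C3=C(OC(=O)C[C@H]3c4ccccc4)C2=C1O[C@H](C)[C@@H](C)C2=O
A2 | alternative 2 | 4-lavandulyl-4-prenyl-3-alkoxycyclobut-2-en-1-one with the ring B chain as enol ether (either epimer at the ring sp3 carbon, which is erased on ring opening) | C=C(C)[C@H](CC=C(C)C)CC1(CC=C(C)C)C(=O)C=C1O[C@H](C)[C@@H](C)CO[Si](C)(C)C(C)(C)C
A3 | alternative 2 | ring A dienone with ethyl ether on C5 and the open ring B chain on the C8a oxygen | C=C(C)[C@H](CC=C(C)C)C[C@]1(CC=C(C)C)C(=O)C=C(OCC)C=C1O[C@H](C)[C@@H](C)CO[Si](C)(C)C(C)(C)C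
A4 | alternative 3 | methyl (2R,3R)-2,3-dimethyl-4-oxo-2,3-dihydro-4H-pyran-5-carboxylate bearing on C6 the quaternary carbon with acetyl, prenyl and lavandulyl | C=C(C)[C@H](CC=C(C)C)C[C@](CC=C(C)C)(C(C)=O)C1=C(C(=O)OC)C(=O)[C@H](C)[C@@H](C)O1
A5 | alternative 3 | C6-unsubstituted dearomatised chromanone core | C=C(C)[C@H](CC=C(C)C)C[C@]1(CC=C(C)C)C(=O)C=C(O)C2=C1O[C@H](C)[C@@H](C)C2=O
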